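The runs are calculated on assumed constants; scatter was added.

**Late readings.** Late in the north-east run the product stands still near 38.5%, and its last reading still shows 60% substrate. The west run has 2.4 equiv of partner against 1.1 equiv, and it ends higher, near 56.5%. So at this substrate concentration and catalyst loading, more partner gave more product. I treat partner as the limiting reagent, although it is charged in excess.

the same everywhere: free catalyst 0.2 mol%

| flask | substrate | partner | remark | time |
|---|---|---|---|---|
| north-east | 16 mM | 1.1 equiv | run made earlier |  |
| south-west | 16 mM | 1.5 equiv | run made earlier |  |
| west | 16 mM | 2.4 equiv | run made earlier |  |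
| north-west | 32 mM | 1.1 equiv | run made earlier |  |
| oak | 16 mM | 1.10 equiv | plug flow through a tube for 4.0 d, no back-mixing | 4.0 d |
| alder | 16 mM | 1.10 equiv (fed, over 4.00 d) | all but partner at the start; partner goes in evenly over 4.00 d, the run ends at 4.0 d | 4.0 d |
| birch | 16 mM | 1.10 equiv | one stirred flow tank at steady state, fed with the mixture as stated, mean residence time 4.0 d |  |
| larch | 16 mM | 1.10 equiv | a closed flask charged with all of it at once and left for 4.0 d | 4.0 d |

| run | time / d | product / % | substrate / % |
|---|---|---|---|
| north-east | 0.625 | 38 | 63 |
| north-east | 1.25 | 40 | 58 |
| north-east | 2.08 | 40 | 60 |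
| north-east | 2.50 | 38 | 61 |
| north-east | 3.00 | 40 | 62 |
| north-east | 4.00 | 37 | 60 |
| south-west | 0.417 | 39 | 60 |
| south-west | 0.833 | 44 | 53 |
| south-west | 1.25 | 46 | 54 |
| south-west | 1.67 | 46 | 50 |
| south-west | 2.08 | 45 | 56 |
| south-west | 2.50 | 47 | 54 |
| west | 0.208 | 31 | 67 |
| west | 0.333 | 43 | 60 |
| west | 0.500 | 49 | 50 |
| west | 0.833 | 56 | 43 |
| west | 1.67 | 56 | 45 |
| west | 2.50 | 57 | 42 |
| north-west | 0.500 | 40 | 57 |
| north-west | 1.04 | 44 | 56 |
| north-west | 1.25 | 46 | 57 |
| north-west | 2.08 | 44 | 56 |
| north-west | 2.50 | 45 | 56 |

(standard deviation of a reading: 1.5 percentage points)

- the stated concentrations are those of everything mixed, before any reaction; amounts are the same in each set-up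
- the analysis behind the earlier runs scatters by 1.5 percentage points, standard deviation
- the feed brings no volume worth counting
- the earlier runs were made in a closed, stirred flask

- the set-up with the highest amount of product at the outlet or at the end, in percent of the substrate put in ("none" if the first two lie within 2 percentage points) (oak / alder / birch / larch / none)
- amount of product at the outlet or at the end, in percent of the substrate put in, oak
- amount of product at the outlet or at the end, in percent of the substrate put in, alder
- amount of product at the outlet or at the end, in percent of the substrate put in, birch
- amount of product at the outlet or at the end, in percent of the substrate put in, larch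

**Partner cost.** Write the balance of partner: what you charge is either spent on making product or lost. Take the partner cost as equivalents charged per equivalent of product. It reads 2.86 in the north-east run and 4.25 in the west run. At this substrate concentration and catalyst loading, that is a slope of 1.07 per equivalent. The south-west run, read separately, gives 3.26, and the line gives 3.29. Run the line back to zero charge and you get 1.68. I read this as the floor cost, my estimate of the partner spent per product while c partner stays near zero.

**Two extremes.** First, charge everything at once. Larch is the north-east recipe in a closed flask, and each plug in oak lives the same history, so I expect both near 38.5%. Second, hold c partner near zero throughout. Then 1.10 equiv at the floor cost gives an estimate of 65.5%. Alder and birch keep c partner above zero but under the full charge, so I place both inside this bracket. My bet is alder.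

**The forecast.** It gives none as best, with oak 39%, alder 5%, birch 33% and larch 39%. Its ground for alder: “Alder starves while the catalyst dies”. Its figure for alder lies under my bracket.

**The result.** The best is alder: alder 51.4%, birch 44.6%, oak 39.0%, larch 39.0%. These reactions ran:

    partner + free catalyst → catalyst intermediate A (k = 6900 L mol⁻¹ h⁻¹)
    substrate + catalyst intermediate A → catalyst intermediate B (k = 4800 L mol⁻¹ h⁻¹)
    catalyst intermediate B ⇌ by-product + catalyst intermediate C (K = 0.00600 M, k = 5800 h⁻¹)
    catalyst intermediate C ⇌ free catalyst + product (K = 0.0190 M, k = 140 h⁻¹)
    partner → decomposed reagent (k = 0.150 h⁻¹)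

The highest c partner in alder was 0.730 mM, far lower than the 17.6 mM charged at once in larch. Reckoned on the full charge, the partner cost in alder was 2.14, above the floor 1.68 and below the 2.82 of larch. Take larch with 4.40 equiv of partner. The floor cost and slope give 68.9%, and that flask gave 71.3%.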